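Retrosynthetic cuts: (i) the six phenolic O–H bonds (MOM ethers); (ii) C2(flavanone)–C1′(B ring), giving arylboronic acid 17 and 6,8-diprenylchromone 22; (iii) C2–aryl of the dihydrobenzofuran, giving 2-carboxylic acid 13 and iodide 15; (iv) O1–C2 of the dihydrobenzofuran, redrawn as the acyl–O bond of α-bromo lactone 11; (v) C4–aryl of the lactone, giving coumarin 5 and boronic acid 8.
Enabling feature: ring O1–C2–C3–C3a–C7a is fused to the resorcinol-type B ring and carries the 3,5-dioxygenated aryl group on C3. It is a 4-aryl-3,4-dihydrocoumarin ring (O1, C=O, Cα, C4, C4a, C8a) less its carbonyl carbon; phenolic O1 can leave the acyl carbon and return on Cα, which pushes that carbon out of the ring as a carboxyl group.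
Forward order: pyranone ring (Pechmann) → C4 arylation → α-bromination → 6→5 ring contraction → the expelled CO2H is traded for the 4-oxygenated aryl group → Cl placeholder to B(OH)2 → addition to chromone 22 (A/C rings, made separately from phloroacetophenone) → global deprotection.
Stereochemistry: C3 of the dihydrobenzofuran is set by Rh/(R)-SEGPHOS catalysis. C2 is relayed from it (anti bromination, SN2 inversion, then anti capture of the C2 radical; trans is also the thermodynamic isomer). C2 of the flavanone is set independently by a second, catalyst-controlled Rh addition.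
Helpers and their removal: Br (leaves in step 7), CO2H (leaves as CO2 in step 9), Cl (replaced in step 10), MOM (step 15).

Key step: step 7

Assumption: the sense of induction in steps 5 and 14 is taken from the usual quadrant model of biaryl-bisphosphine Rh–aryl complexes ((R)-ligand → (4R)-lactone, (S)-ligand → (2S)-flavanone); if a sense should prove opposite, the antipodal ligand is used.

Step 1
Reactants: 1 4-chlororesorcinol; 2 DL-malic acid
Product: 4 6-chloro-7-hydroxy-2H-chromen-2-one, via 3-oxopropanoic acid 3 (not isolated)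
Conditions: conc. H2SO4, 110 °C
Reagents that add atoms: none
Why: von Pechmann condensation, in which hot sulfuric acid decarbonylates malic acid to 3-oxopropanoic acid, which attacks the only free position of 1 that is para to one OH and ortho to the other and then lactonises, while Cl blocks the alternative site and stays as a placeholder for boron.

Step 2
Reactants: 4 6-chloro-7-hydroxy-2H-chromen-2-one
Product: 5 6-chloro-7-(methoxymethoxy)-2H-chromen-2-one
Conditions: MOMCl, i-Pr2NEt, CH2Cl2, 0 °C → rt
Reagents that add atoms: chloromethyl methyl ether COCCl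
Why: Standard O-alkylation of an acidic phenol, giving an acetal that is stable to all basic, organometallic and photoredox steps ahead and is removed only in the last step.

Step 3
Reactants: 6 5-bromoresorcinol
Product: 7 1-bromo-3,5-bis(methoxymethoxy)benzene
Conditions: MOMCl, i-Pr2NEt, CH2Cl2, 0 °C → rt
Reagents that add atoms: chloromethyl methyl ether COCCl
Why: Standard double O-alkylation of a phenol with MOMCl and a hindered amine base.

Step 4
Reactants: 7 1-bromo-3,5-bis(methoxymethoxy)benzene
Product: 8 [3,5-bis(methoxymethoxy)phenyl]boronic acid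
Conditions: B2(OH)4, XPhos Pd G2 (cat.), XPhos (cat.), KOAc, EtOH, 80 °C
Reagents that add atoms: tetrahydroxydiboron OB(O)B(O)O
Why: Pd-catalysed Miyaura-type borylation with tetrahydroxydiboron gives the free boronic acid directly and avoids an aryllithium next to two MOM directing groups.

Step 5
Reactants: 5 6-chloro-7-(methoxymethoxy)-2H-chromen-2-one; 8 [3,5-bis(methoxymethoxy)phenyl]boronic acid
Product: 9 (4R)-4-[3,5-bis(methoxymethoxy)phenyl]-6-chloro-7-(methoxymethoxy)-3,4-dihydro-2H-chromen-2-one
Conditions: Rh(acac)(C2H4)2 (cat.), (R)-SEGPHOS (cat.), dioxane/H2O, 60 °C, excess 8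
Reagents that add atoms: none
Why: Rh-catalysed asymmetric 1,4-addition of an arylboronic acid to a coumarin (Hayashi–Miyaura reaction), in which the (R)-SEGPHOS Rh–aryl species inserts the C3=C4 bond from one face and sets C4 as (R), the future C3 of the dihydrobenzofuran, with aryl chloride and MOM groups inert.

Step 6
Reactants: 9 (4R)-4-[3,5-bis(methoxymethoxy)phenyl]-6-chloro-7-(methoxymethoxy)-3,4-dihydro-2H-chromen-2-one
Product: 11 (3S,4R)-3-bromo-4-[3,5-bis(methoxymethoxy)phenyl]-6-chloro-7-(methoxymethoxy)-3,4-dihydro-2H-chromen-2-one, via lithium enolate 10 (not isolated)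
Conditions: LiHMDS, THF, −78 °C; NBS, −78 °C; aq. NH4Cl
Reagents that add atoms: N-bromosuccinimide O=C1CCC(=O)N1Br
Why: Kinetic enolate formation at low temperature (no loss of aryloxide) and electrophilic bromination from the face opposite the pseudo-axial C4 aryl group should give the 3,4-trans α-bromo lactone, and a minor cis epimer would be harmless because C2 is re-made in step 9.

Step 7
Reactants: 11 (3S,4R)-3-bromo-4-[3,5-bis(methoxymethoxy)phenyl]-6-chloro-7-(methoxymethoxy)-3,4-dihydro-2H-chromen-2-one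
Product: 13 (2R,3R)-3-[3,5-bis(methoxymethoxy)phenyl]-5-chloro-6-(methoxymethoxy)-2,3-dihydro-1-benzofuran-2-carboxylic acid, via ring-opened dilithium bromocarboxylate phenoxide 12 (not isolated)
Conditions: LiOH, THF/H2O, 0 °C → rt; then cold dil. HCl to pH 4
Reagents that add atoms: lithium hydroxide [Li+].[OH-]
Why: Hydroxide adds to the aryl-ester carbonyl of 11 (the most electrophilic site), the C(=O)–O1 bond breaks, and the freed phenoxide O1 of 12 displaces bromide at the former lactone α-carbon, so the six-membered ring O1–C(=O)–Cα–C4–C4a–C8a shrinks to the five-membered ring O1–C2–C3–C3a–C7a and the carbonyl carbon is pushed out as the C2 carboxylate. The closest known reaction type is the Perkin coumarin-to-benzofuran ring contraction of 3-halocoumarins, here in its sp3 form, which is also the base-induced contraction of α-halo or α-sulfonyloxy δ-lactones to tetrahydrofuran-2-carboxylates. The single ring closure is a 5-exo-tet SN2 O-alkylation. C3 is untouched and keeps the (R) configuration from step 5, while the new C2 centre arises by inversion of the (3S) C–Br centre that had been placed anti to the C4 aryl group, which gives the trans (2R,3R) acid, also the more stable epimer. The step needs acyl attack and substitution to win over loss of HBr: in the lactone H-4 and Br are syn, so no anti-periplanar E2 is available, and after ring opening the intramolecular 5-exo attack of the phenoxide should outrun any intermolecular base. MOM ethers and the aryl chloride are inert to aqueous LiOH, and the 2-carboxylate has no β-aryloxy leaving group, so no retro-oxa-Michael opening can follow.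

Step 8
Reactants: 14 4-iodophenol
Product: 15 1-iodo-4-(methoxymethoxy)benzene
Conditions: MOMCl, i-Pr2NEt, CH2Cl2, 0 °C → rt
Reagents that add atoms: chloromethyl methyl ether COCCl
Why: Standard O-alkylation of a phenol with MOMCl and a hindered amine base.

Step 9
Reactants: 13 (2R,3R)-3-[3,5-bis(methoxymethoxy)phenyl]-5-chloro-6-(methoxymethoxy)-2,3-dihydro-1-benzofuran-2-carboxylic acid; 15 1-iodo-4-(methoxymethoxy)benzene
Product: 16 (2R,3R)-3-[3,5-bis(methoxymethoxy)phenyl]-5-chloro-6-(methoxymethoxy)-2-[4-(methoxymethoxy)phenyl]-2,3-dihydro-1-benzofuran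
Conditions: Ir[dF(CF3)ppy]2(dtbbpy)PF6 (cat.), NiCl2·glyme (cat.), dtbbpy (cat.), Cs2CO3, DMF, blue LEDs, rt
Reagents that add atoms: none
Why: Metallaphotoredox decarboxylative arylation of an α-oxy acid, in which oxidation of the caesium carboxylate and loss of CO2 give the C2 α-aryloxy radical, which is captured by the aryl–Ni species and coupled on the face anti to the C3 aryl group to give the trans (2R,3R) product, while the electron-rich, ortho-substituted C–Cl bond should not add to Ni at room temperature.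

Step 10
Reactants: 16 (2R,3R)-3-[3,5-bis(methoxymethoxy)phenyl]-5-chloro-6-(methoxymethoxy)-2-[4-(methoxymethoxy)phenyl]-2,3-dihydro-1-benzofuran
Product: 17 {(2R,3R)-3-[3,5-bis(methoxymethoxy)phenyl]-6-(methoxymethoxy)-2-[4-(methoxymethoxy)phenyl]-2,3-dihydro-1-benzofuran-5-yl}boronic acid
Conditions: B2(OH)4, XPhos Pd G2 (cat.), XPhos (cat.), KOAc, EtOH, 80 °C
Reagents that add atoms: tetrahydroxydiboron OB(O)B(O)O
Why: Pd/XPhos-catalysed Miyaura-type borylation of an aryl chloride turns the placeholder into the boronic acid under weakly basic conditions that leave the MOM ethers and both benzylic stereocentres alone.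

Step 11
Reactants: 18 2′,4′,6′-trihydroxyacetophenone
Product: 19 1-[2,4,6-trihydroxy-3,5-bis(3-methylbut-2-en-1-yl)phenyl]ethanone
Conditions: prenyl bromide, KOH, H2O, 0 °C → rt
Reagents that add atoms: prenyl bromide CC(C)=CCBr
Why: C-alkylation of the ambident phloroglucinol phenolate in water (a protic medium favours C over O) at the two equivalent free ring positions, with stoichiometry and low temperature limiting geminal over-alkylation.

Step 12
Reactants: 19 1-[2,4,6-trihydroxy-3,5-bis(3-methylbut-2-en-1-yl)phenyl]ethanone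
Product: 20 1-[2-hydroxy-4,6-bis(methoxymethoxy)-3,5-bis(3-methylbut-2-en-1-yl)phenyl]ethanone
Conditions: MOMCl (2 equiv), i-Pr2NEt, CH2Cl2, 0 °C
Reagents that add atoms: chloromethyl methyl ether COCCl
Why: Two of the three phenols are alkylated while one ortho OH is held back by its hydrogen bond to the acetyl group, and since the two ortho OH groups are equivalent only one product can result.

Step 13
Reactants: 20 1-[2-hydroxy-4,6-bis(methoxymethoxy)-3,5-bis(3-methylbut-2-en-1-yl)phenyl]ethanone
Product: 22 5,7-bis(methoxymethoxy)-6,8-bis(3-methylbut-2-en-1-yl)-4H-chromen-4-one, via enaminone 21 (not isolated)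
Conditions: Me2NCH(OMe)2, toluene, 90 °C; then AcOH, CH2Cl2, 40 °C
Reagents that add atoms: N,N-dimethylformamide dimethyl acetal COC(OC)N(C)C
Why: Condensation of the methyl ketone with DMF dimethyl acetal gives the enaminone, whose free phenol adds to the β-carbon and expels dimethylamine under mild acid (6-endo-trig addition–elimination, the standard chromone synthesis) without harm to MOM or prenyl groups.

Step 14
Reactants: 17 {(2R,3R)-3-[3,5-bis(methoxymethoxy)phenyl]-6-(methoxymethoxy)-2-[4-(methoxymethoxy)phenyl]-2,3-dihydro-1-benzofuran-5-yl}boronic acid; 22 5,7-bis(methoxymethoxy)-6,8-bis(3-methylbut-2-en-1-yl)-4H-chromen-4-one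
Product: 23 (2S)-2-{(2R,3R)-3-[3,5-bis(methoxymethoxy)phenyl]-6-(methoxymethoxy)-2-[4-(methoxymethoxy)phenyl]-2,3-dihydro-1-benzofuran-5-yl}-5,7-bis(methoxymethoxy)-6,8-bis(3-methylbut-2-en-1-yl)-2,3-dihydro-4H-chromen-4-one
Conditions: [Rh(OH)(cod)]2 (cat.), (S)-MeO-F12-BIPHEP (cat.), toluene/H2O, rt, excess 22
Reagents that add atoms: none
Why: Rh-catalysed asymmetric 1,4-addition of an arylboronic acid to a chromone (Hayashi–Miyaura reaction, known for 5,7-dioxygenated chromones), in which the chiral bisphosphine alone decides the face because the dihydrobenzofuran centres are remote, and sets C2 as (S), while the base-free medium at ambient temperature avoids retro-oxa-Michael opening of the flavanone.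

Step 15
Reactants: 23 (2S)-2-{(2R,3R)-3-[3,5-bis(methoxymethoxy)phenyl]-6-(methoxymethoxy)-2-[4-(methoxymethoxy)phenyl]-2,3-dihydro-1-benzofuran-5-yl}-5,7-bis(methoxymethoxy)-6,8-bis(3-methylbut-2-en-1-yl)-2,3-dihydro-4H-chromen-4-one
Product: 24 (2S)-2-[(2R,3R)-3-(3,5-dihydroxyphenyl)-6-hydroxy-2-(4-hydroxyphenyl)-2,3-dihydro-1-benzofuran-5-yl]-5,7-dihydroxy-6,8-bis(3-methylbut-2-en-1-yl)-2,3-dihydro-4H-chromen-4-one (target)
Conditions: dil. aq. HCl, MeOH, 40 °C
Reagents that add atoms: none
Why: Acid-catalysed transacetalisation of all six MOM ethers to dimethoxymethane under the dilute, mild conditions customary for prenylated flavanones; base is avoided so that flavanone C2 is not scrambled through the chalcone, and reversible ionisation of the p-hydroxybenzylic C2–O1 bond of the dihydrobenzofuran can only return the trans isomer fixed by C3.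

Compound list
1 | 4-chlororesorcinol | Oc1ccc(Cl)c(O)c1 | starting material
2 | DL-malic acid | OC(CC(O)=O)C(O)=O | starting material
3 | 3-oxopropanoic acid | O=CCC(O)=O | intermediate
4 | 6-chloro-7-hydroxy-2H-chromen-2-one | O=c1ccc2cc(Cl)c(O)cc2o1 | intermediate
5 | 6-chloro-7-(methoxymethoxy)-2H-chromen-2-one | COCOc1cc2oc(=O)ccc2cc1Cl | intermediate
6 | 5-bromoresorcinol | Oc1cc(O)cc(Br)c1 | starting material
7 | 1-bromo-3,5-bis(methoxymethoxy)benzene | COCOc1cc(Br)cc(OCOC)c1 | intermediate
8 | [3,5-bis(methoxymethoxy)phenyl]boronic acid | COCOc1cc(OCOC)cc(B(O)O)c1 | intermediate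
9 | (4R)-4-[3,5-bis(methoxymethoxy)phenyl]-6-chloro-7-(methoxymethoxy)-3,4-dihydro-2H-chromen-2-one | O=C1C[C@H](c2cc(OCOC)cc(OCOC)c2)c2cc(Cl)c(OCOC)cc2O1 | intermediate
10 | lithium enolate of 9 | [Li+].[O-]C1=C[C@H](c2cc(OCOC)cc(OCOC)c2)c2cc(Cl)c(OCOC)cc2O1 | intermediate
11 | (3S,4R)-3-bromo-4-[3,5-bis(methoxymethoxy)phenyl]-6-chloro-7-(methoxymethoxy)-3,4-dihydro-2H-chromen-2-one (Br trans to aryl) | O=C1[C@@H](Br)[C@H](c2cc(OCOC)cc(OCOC)c2)c2cc(Cl)c(OCOC)cc2O1 | intermediate
12 | dilithium (2S,3R)-2-bromo-3-[3,5-bis(methoxymethoxy)phenyl]-3-[5-chloro-4-(methoxymethoxy)-2-oxidophenyl]propanoate | [Li+].[Li+].[O-]C(=O)[C@@H](Br)[C@H](c1cc(OCOC)cc(OCOC)c1)c1cc(Cl)c(OCOC)cc1[O-] | intermediate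
13 | (2R,3R)-3-[3,5-bis(methoxymethoxy)phenyl]-5-chloro-6-(methoxymethoxy)-2,3-dihydro-1-benzofuran-2-carboxylic acid (trans) | OC(=O)[C@@H]1Oc2cc(OCOC)c(Cl)cc2[C@H]1c1cc(OCOC)cc(OCOC)c1 | intermediate
14 | 4-iodophenol | Oc1ccc(I)cc1 | starting material
15 | 1-iodo-4-(methoxymethoxy)benzene | COCOc1ccc(I)cc1 | intermediate
16 | (2R,3R)-3-[3,5-bis(methoxymethoxy)phenyl]-5-chloro-6-(methoxymethoxy)-2-[4-(methoxymethoxy)phenyl]-2,3-dihydro-1-benzofuran (trans) | COCOc1ccc(cc1)[C@@H]1Oc2cc(OCOC)c(Cl)cc2[C@H]1c1cc(OCOC)cc(OCOC)c1 | intermediate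
17 | {(2R,3R)-3-[3,5-bis(methoxymethoxy)phenyl]-6-(methoxymethoxy)-2-[4-(methoxymethoxy)phenyl]-2,3-dihydro-1-benzofuran-5-yl}boronic acid | COCOc1ccc(cc1)[C@@H]1Oc2cc(OCOC)c(B(O)O)cc2[C@H]1c1cc(OCOC)cc(OCOC)c1 | intermediate
18 | 2′,4′,6′-trihydroxyacetophenone | CC(=O)c1c(O)cc(O)cc1O | starting material
19 | 1-[2,4,6-trihydroxy-3,5-bis(3-methylbut-2-en-1-yl)phenyl]ethanone | CC(=O)c1c(O)c(CC=C(C)C)c(O)c(CC=C(C)C)c1O | intermediate
20 | 1-[2-hydroxy-4,6-bis(methoxymethoxy)-3,5-bis(3-methylbut-2-en-1-yl)phenyl]ethanone | CC(=O)c1c(O)c(CC=C(C)C)c(OCOC)c(CC=C(C)C)c1OCOC | intermediate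
21 | (E)-3-(dimethylamino)-1-[2-hydroxy-4,6-bis(methoxymethoxy)-3,5-bis(3-methylbut-2-en-1-yl)phenyl]prop-2-en-1-one | CN(C)/C=C/C(=O)c1c(O)c(CC=C(C)C)c(OCOC)c(CC=C(C)C)c1OCOC | intermediate
22 | 5,7-bis(methoxymethoxy)-6,8-bis(3-methylbut-2-en-1-yl)-4H-chromen-4-one | O=c1ccoc2c(CC=C(C)C)c(OCOC)c(CC=C(C)C)c(OCOC)c12 | intermediate
23 | hexa-MOM ether of the target, (2S) at the flavanone and (2R,3R) at the dihydrobenzofuran | CC(C)=CCc1c(OCOC)c(CC=C(C)C)c2c(c1OCOC)C(=O)C[C@@H](c1cc3c(cc1OCOC)O[C@@H](c1ccc(OCOC)cc1)[C@@H]3c1cc(OCOC)cc(OCOC)c1)O2 | intermediate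
24 | (2S)-2-[(2R,3R)-3-(3,5-dihydroxyphenyl)-6-hydroxy-2-(4-hydroxyphenyl)-2,3-dihydro-1-benzofuran-5-yl]-5,7-dihydroxy-6,8-bis(3-methylbut-2-en-1-yl)-2,3-dihydro-4H-chromen-4-one | CC(C)=CCc1c(O)c(CC=C(C)C)c2c(c1O)C(=O)C[C@@H](c1cc3c(cc1O)O[C@@H](c1ccc(O)cc1)[C@@H]3c1cc(O)cc(O)c1)O2 | target

Total step count: 15. Longest linear sequence: 9 steps (1, 2, 5, 6, 7, 9, 10, 14, 15; the branch 3, 4, 5, 6, 7, 9, 10, 14, 15 is equally long).

Steps most likely to fail

Step 14. Protodeboronation of the electron-rich, ortho-alkoxy boronic acid may outrun the slow insertion of the hindered aryl–Rh species into the electron-rich chromone, and facial discrimination may erode. The fallback sets out from 16 (together with 20) and comes back at 23; it separates C–C bond formation from stereocontrol.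
- Suzuki–Miyaura vinylation of 16 (potassium vinyltrifluoroborate, Pd(OAc)2/RuPhos, K2CO3, THF/H2O) would give the 5-vinyl compound F1.
- Lemieux–Johnson cleavage (OsO4 cat., NaIO4) would give the 5-carbaldehyde F2.
- Claisen–Schmidt condensation with 20 (KOH, EtOH) would give the chalcone F3.
- NaOAc in refluxing EtOH would close the flavanone as both C2 epimers, 23 together with the (2R)-epimer F4.
- Noyori–Ikariya transfer hydrogenation used as a kinetic resolution ([Cp*RhCl((R,R)-TsDPEN)], HCO2H/Et3N, EtOAc) should reduce only the (2R) ketone to the cis-flavan-4-ol F5. It leaves 23, which is separated and carried into step 15.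

Step 9. Slow oxidative addition of the electron-rich aryl iodide, β-hydride loss from the alkyl–Ni species with aromatisation to a benzofuran, or poor facial selectivity at the C2 radical may spoil the coupling. The fallback sets out from 13 (with 15) and comes back at 16.
- Esterification with N-hydroxyphthalimide (DIC, DMAP cat., CH2Cl2) would give the redox-active ester F6.
- F6 is coupled with 15 in the dark by Ni-catalysed reductive cross-electrophile coupling (NiBr2·glyme, dtbbpy, Zn, DMA). The radical then arises by reduction of a pre-activated ester instead of photo-oxidation of the carboxylate.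

Step 15. Brønsted acid may add the flanking phenols across the prenyl double bonds (chroman formation). It may also ionise the doubly activated benzylic C2–O bond of the flavanone with loss of configuration, or leave MOM groups behind. The fallback sets out from 23 and comes back at 24.
- Silylative exchange with TMSOTf/2,2′-bipyridyl (CH2Cl2, 0 °C) in a buffered, non-protic medium would convert all aryl MOM ethers into the hexakis(trimethylsilyl) ether F7.
- F7 is hydrolysed with water at neutral pH.

Further compounds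
F1 | step 14 | (2R,3R)-3-[3,5-bis(methoxymethoxy)phenyl]-5-ethenyl-6-(methoxymethoxy)-2-[4-(methoxymethoxy)phenyl]-2,3-dihydro-1-benzofuran | COCOc1ccc(cc1)[C@@H]1Oc2cc(OCOC)c(C=C)cc2[C@H]1c1cc(OCOC)cc(OCOC)c1
F2 | step 14 | (2R,3R)-3-[3,5-bis(methoxymethoxy)phenyl]-6-(methoxymethoxy)-2-[4-(methoxymethoxy)phenyl]-2,3-dihydro-1-benzofuran-5-carbaldehyde | COCOc1ccc(cc1)[C@@H]1Oc2cc(OCOC)c(C=O)cc2[C@H]1c1cc(OCOC)cc(OCOC)c1
F3 | step 14 | (E)-chalcone from 20 and F2 | CC(C)=CCc1c(OCOC)c(CC=C(C)C)c(O)c(c1OCOC)C(=O)/C=C/c1cc2c(cc1OCOC)O[C@@H](c1ccc(OCOC)cc1)[C@@H]2c1cc(OCOC)cc(OCOC)c1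
F4 | step 14 | (2R)-epimer of 23 | CC(C)=CCc1c(OCOC)c(CC=C(C)C)c2c(c1OCOC)C(=O)C[C@H](c1cc3c(cc1OCOC)O[C@@H](c1ccc(OCOC)cc1)[C@@H]3c1cc(OCOC)cc(OCOC)c1)O2
F5 | step 14 | (2R,4R)-cis-flavan-4-ol from F4 | CC(C)=CCc1c(OCOC)c(CC=C(C)C)c2c(c1OCOC)[C@H](O)C[C@H](c1cc3c(cc1OCOC)O[C@@H](c1ccc(OCOC)cc1)[C@@H]3c1cc(OCOC)cc(OCOC)c1)O2
F6 | step 9 | 1,3-dioxoisoindolin-2-yl ester of 13 | O=C(ON1C(=O)c2ccccc2C1=O)[C@@H]1Oc2cc(OCOC)c(Cl)cc2[C@H]1c1cc(OCOC)cc(OCOC)c1
F7 | step 15 | hexakis(trimethylsilyl) ether of 24 | CC(C)=CCc1c(O[Si](C)(C)C)c(CC=C(C)C)c2c(c1O[Si](C)(C)C)C(=O)C[C@@H](c1cc3c(cc1O[Si](C)(C)C)O[C@@H](c1ccc(O[Si](C)(C)C)cc1)[C@@H]3c1cc(O[Si](C)(C)C)cc(O[Si](C)(C)C)c1)O2
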